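## Retrosynthetic overview

1. C6–CH3 is formed last: a bicyclic ozonide (2,3,7-trioxabicyclo[2.2.1]heptane) is opened at C6 to a 1,2-dioxanyl peroxycarbenium ion and methylated axially, trans to the C4 methyl; the C3 hemiketal then equilibrates (proposed new step).
2. The ozonide comes from a cobalt-mediated aerobic ring expansion (four- to six-membered) of a 2-siloxycyclobutanol: O2 is inserted into the C3–C6 bond, then Me3SiOH is lost.
3. The cyclobutanol comes from Reformatsky addition (C2–C3) to a 2-alkyl-2-siloxycyclobutanone, made by C-alkylation (C6–C7) of the enediolate of an acyloin-derived cyclobutene bis-silyl ether; C4 comes from (R)-methylsuccinic anhydride.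
4. The side-chain iodide comes from phenylacetylene and 1,5-dibromopentane, copper-catalysed coupling with (S)-3-bromo-2-methylpropan-1-ol (C8), Lindlar reduction (Z-alkene) and iodination.
5. Ring order: cyclobutene (acyloin) → cyclobutanone/cyclobutanol → bicyclic ozonide (ring expansion) → monocyclic 1,2-dioxane.

Assumption: (R)-methylsuccinic anhydride and (S)-3-bromo-2-methylpropan-1-ol are taken as catalogue chemicals; target atoms are numbered O1, O2, C3 (hemiketal), C4, C5, C6 in the ring and C7–C16 along the side chain.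

## Route

Step 1
Reactants: 1 phenylacetylene; 2 1,5-dibromopentane
Product: 4 (7-bromohept-1-yn-1-yl)benzene, via lithium phenylacetylide 3 (not isolated)
Conditions: n-BuLi (1.0 equiv), THF, −78 → 0 °C; then 2 (3 equiv), DMPU, 0 °C → rt
Reagents that add atoms: none
Why: SN2 alkylation of a lithium acetylide by a primary bromide; the excess of dibromide suppresses double alkylation and no stereocentre is formed.

Step 2
Reactants: 4 (7-bromohept-1-yn-1-yl)benzene; 5 (S)-3-bromo-2-methylpropan-1-ol
Product: 8 (R)-2-methyl-10-phenyldec-9-yn-1-ol, via Grignard reagent 6 (not isolated), via magnesium alkoxide 7 (not isolated)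
Conditions: 4, Mg, THF, 40 °C; 5, i-PrMgCl (1.0 equiv), THF, −20 °C; then combine, Li2CuCl4 (3 mol%), −20 → 0 °C; NH4Cl aq.
Reagents that add atoms: none
Why: Kochi-type copper-catalysed sp3–sp3 cross-coupling of the alkyl Grignard reagent with the primary bromide of the pre-formed alkoxide; the C8 stereocentre is carried over from 5 because no bond to it is broken (the descriptor changes from S to R only through the priority change).

Step 3
Reactants: 8 (R)-2-methyl-10-phenyldec-9-yn-1-ol
Product: 9 (2R,9Z)-2-methyl-10-phenyldec-9-en-1-ol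
Conditions: H2 (1 atm), Pd/CaCO3 poisoned with Pb(OAc)2 (5 mol% Pd), quinoline, EtOAc, rt
Reagents that add atoms: none
Why: Lindlar semihydrogenation; syn delivery of H2 on the poisoned palladium surface gives the Z-alkene and stops at the alkene stage.

Step 4
Reactants: 9 (2R,9Z)-2-methyl-10-phenyldec-9-en-1-ol
Product: 10 [(1Z,9R)-10-iodo-9-methyldec-1-en-1-yl]benzene
Conditions: I2, PPh3, imidazole, CH2Cl2, 0 °C → rt
Reagents that add atoms: iodine, II
Why: Appel-type iodination (SN2 at the primary carbon of the alkoxyphosphonium salt); the stereocentre and the Z-alkene are not involved.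

Step 5
Reactants: 11 (3R)-3-methyloxolane-2,5-dione ((R)-methylsuccinic anhydride)
Product: 12 dimethyl (2R)-2-methylbutanedioate
Conditions: MeOH, H2SO4 (cat.), reflux
Reagents that add atoms: methanol, CO
Why: Acid-catalysed anhydride methanolysis followed by Fischer esterification; the chiral-pool stereocentre (later C4) is not enolised under acid.

Step 6
Reactants: 12 dimethyl (2R)-2-methylbutanedioate
Product: 13 (3R)-3-methyl-1,2-bis[(trimethylsilyl)oxy]cyclobut-1-ene
Conditions: Na (4.2 equiv), Me3SiCl (4.5 equiv), toluene, reflux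
Reagents that add atoms: chlorotrimethylsilane, C[Si](C)(C)Cl
Why: Rühlmann acyloin condensation (sodium-mediated reductive ester coupling with silyl trapping) closes the four-membered enediol bis-silyl ether; alkoxide is trapped as it forms, so the stereocentre is retained.

Step 7
Reactants: 13 (3R)-3-methyl-1,2-bis[(trimethylsilyl)oxy]cyclobut-1-ene; 10 [(1Z,9R)-10-iodo-9-methyldec-1-en-1-yl]benzene
Product: 15 (4R)-4-methyl-2-[(2R,9Z)-2-methyl-10-phenyldec-9-en-1-yl]-2-[(trimethylsilyl)oxy]cyclobutan-1-one (both C2 epimers), via lithium enolate 14 (not isolated)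
Conditions: MeLi (1.05 equiv), THF, 0 °C → rt; then DMPU, 10 (0.9 equiv), −20 °C → rt
Reagents that add atoms: none
Why: MeLi cleaves one O–Si bond to the lithium enediolate monosilyl ether 14, whose regioisomers equilibrate by O-to-O silyl transfer, and SN2 C-alkylation (enolate alkylation) by the primary iodide then occurs at the less hindered ring carbon remote from the methyl-bearing centre; the new quaternary carbon forms as both epimers (harmless, it is planarised in step 10) and C4, now α to the ketone, is not deprotonated by the weakly basic siloxy enolate.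

Step 8
Reactants: 15 (4R)-4-methyl-2-[(2R,9Z)-2-methyl-10-phenyldec-9-en-1-yl]-2-[(trimethylsilyl)oxy]cyclobutan-1-one; 16 methyl bromoacetate
Product: 18 methyl 2-[(2R)-1-hydroxy-2-methyl-4-[(2R,9Z)-2-methyl-10-phenyldec-9-en-1-yl]-4-[(trimethylsilyl)oxy]cyclobutyl]acetate (isomer mixture at ring C1 and C4), via Reformatsky reagent 17 (not isolated)
Conditions: 16, Zn dust (Me3SiCl-activated), THF, 40 °C; then 15, 0 °C → rt; NH4Cl aq.
Reagents that add atoms: none
Why: Reformatsky reaction; the weakly basic zinc enolate adds to the strained, electrophilic cyclobutanone without enolising it, so C4 is kept, and the new carbinol centre forms as a mixture that does not matter because it becomes the equilibrating hemiketal carbon C3.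

Step 9
Reactants: 18 methyl 2-[(2R)-1-hydroxy-2-methyl-4-[(2R,9Z)-2-methyl-10-phenyldec-9-en-1-yl]-4-[(trimethylsilyl)oxy]cyclobutyl]acetate
Product: 20 methyl 2-[(6R)-6-methyl-4-[(2R,9Z)-2-methyl-10-phenyldec-9-en-1-yl]-2,3,7-trioxabicyclo[2.2.1]heptan-1-yl]acetate (both bridgehead diastereomers; the bridgeheads are C3 and C6 of the target), via silyl dioxanol 19 (not isolated)
Conditions: Co(acac)2 (20 mol%), O2 (1 atm), ClCH2CH2Cl, 40 °C; then PPTS (10 mol%), MgSO4, CH2Cl2, rt
Reagents that add atoms: dioxygen, O=O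
Why: Cobalt-catalysed aerobic oxidative ring expansion of a cyclobutanol: the cobalt-bound alkoxy radical at C3 undergoes strain-driven β-scission of the C3–C6 bond toward the tertiary α-siloxy radical, O2 is trapped at C6 and the hydroperoxide closes onto the new C3 ketone to the 1,2-dioxan-3-ol 19 (C4 is not involved, and all C3/C6 isomers converge), after which acid-catalysed loss of Me3SiOH bridges C3–O–C6 to the bicyclic ozonide.

Step 10
Reactants: 20 methyl 2-[(6R)-6-methyl-4-[(2R,9Z)-2-methyl-10-phenyldec-9-en-1-yl]-2,3,7-trioxabicyclo[2.2.1]heptan-1-yl]acetate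
Product: 22 methyl 2-[(3S,4R,6S)-3-hydroxy-4,6-dimethyl-6-[(2R,9Z)-2-methyl-10-phenyldec-9-en-1-yl]-1,2-dioxan-3-yl]acetate (CNP0217486.1), via silyl ketal 21 (not isolated)
Conditions: AlMe3 (3 equiv), Me3SiOTf (1.2 equiv), CH2Cl2, −78 °C; NaHCO3 aq.; then AcOH–THF–H2O, 0 °C
Reagents that add atoms: trimethylaluminium, C[Al](C)C
Why: Proposed new method: Me3SiOTf ionises the ether bridge of the ozonide at the more electron-rich bridgehead C6 (C3 is deactivated by the β-ester) to a half-chair 1,2-dioxan-6-yl peroxycarbenium ion carrying C3–OSiMe3, AlMe3 delivers methyl along the axial trajectory on the face opposite to the pseudo-equatorial C4 methyl (chair-like transition state, side chain ends equatorial), which sets C6 as S (4,6-trans methyls), and desilylation frees the hemiketal, whose C3 centre equilibrates by ring–chain tautomerism to the anomerically favoured axial OH of the target; the closest known reactions are Lewis-acid-mediated allylations of peroxycarbenium ions generated from ozonides and alkoxy-1,2-dioxolanes or -dioxanes, and AlMe3/Me3SiOTf C-methylation of six-membered oxocarbenium ions with axial attack.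

## Compound list

1 | phenylacetylene | C#Cc1ccccc1 | starting material
2 | 1,5-dibromopentane | BrCCCCCBr | starting material
3 | lithium phenylacetylide | [Li]C#Cc1ccccc1 | intermediate
4 | (7-bromohept-1-yn-1-yl)benzene | BrCCCCCC#Cc1ccccc1 | intermediate
5 | (S)-3-bromo-2-methylpropan-1-ol | OC[C@H](C)CBr | starting material
6 | (7-phenylhept-6-yn-1-yl)magnesium bromide | Br[Mg]CCCCCC#Cc1ccccc1 | intermediate
7 | chloromagnesium (S)-3-bromo-2-methylpropan-1-olate | Cl[Mg]OC[C@H](C)CBr | intermediate
8 | (R)-2-methyl-10-phenyldec-9-yn-1-ol | OC[C@H](C)CCCCCCC#Cc1ccccc1 | intermediate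
9 | (2R,9Z)-2-methyl-10-phenyldec-9-en-1-ol | OC[C@H](C)CCCCCC/C=C\c1ccccc1 | intermediate
10 | [(1Z,9R)-10-iodo-9-methyldec-1-en-1-yl]benzene | IC[C@H](C)CCCCCC/C=C\c1ccccc1 | intermediate
11 | (3R)-3-methyloxolane-2,5-dione | O=C1OC(=O)C[C@H]1C | starting material
12 | dimethyl (2R)-2-methylbutanedioate | COC(=O)C[C@H](C(=O)OC)C | intermediate
13 | (3R)-3-methyl-1,2-bis[(trimethylsilyl)oxy]cyclobut-1-ene | C[Si](C)(C)OC1=C(O[Si](C)(C)C)C[C@H]1C | intermediate
14 | lithium (4R)-4-methyl-2-[(trimethylsilyl)oxy]cyclobut-1-en-1-olate | [Li]OC1=C(O[Si](C)(C)C)C[C@H]1C | intermediate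
15 | (4R)-4-methyl-2-[(2R,9Z)-2-methyl-10-phenyldec-9-en-1-yl]-2-[(trimethylsilyl)oxy]cyclobutan-1-one (both C2 epimers) | O=C1C(O[Si](C)(C)C)(C[C@H](C)CCCCCC/C=C\c2ccccc2)C[C@H]1C | intermediate
16 | methyl bromoacetate | COC(=O)CBr | starting material
17 | bromo(2-methoxy-2-oxoethyl)zinc | Br[Zn]CC(=O)OC | intermediate
18 | methyl 2-[(2R)-1-hydroxy-2-methyl-4-[(2R,9Z)-2-methyl-10-phenyldec-9-en-1-yl]-4-[(trimethylsilyl)oxy]cyclobutyl]acetate (isomer mixture at ring C1 and C4) | COC(=O)CC1(O)C(O[Si](C)(C)C)(C[C@H](C)CCCCCC/C=C\c2ccccc2)C[C@H]1C | intermediate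
19 | methyl 2-[(4R)-3-hydroxy-4-methyl-6-[(2R,9Z)-2-methyl-10-phenyldec-9-en-1-yl]-6-[(trimethylsilyl)oxy]-1,2-dioxan-3-yl]acetate (isomer mixture at C3 and C6) | COC(=O)CC1(O)OOC(O[Si](C)(C)C)(C[C@H](C)CCCCCC/C=C\c2ccccc2)C[C@H]1C | intermediate
20 | methyl 2-[(6R)-6-methyl-4-[(2R,9Z)-2-methyl-10-phenyldec-9-en-1-yl]-2,3,7-trioxabicyclo[2.2.1]heptan-1-yl]acetate (both bridgehead diastereomers) | COC(=O)CC12OOC(C[C@H](C)CCCCCC/C=C\c3ccccc3)(O1)C[C@H]2C | intermediate
21 | methyl 2-[(4R,6S)-4,6-dimethyl-6-[(2R,9Z)-2-methyl-10-phenyldec-9-en-1-yl]-3-[(trimethylsilyl)oxy]-1,2-dioxan-3-yl]acetate (C3 epimers) | COC(=O)CC1(O[Si](C)(C)C)OO[C@@](C)(C[C@H](C)CCCCCC/C=C\c2ccccc2)C[C@H]1C | intermediate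
22 | methyl 2-[(3S,4R,6S)-3-hydroxy-4,6-dimethyl-6-[(2R,9Z)-2-methyl-10-phenyldec-9-en-1-yl]-1,2-dioxan-3-yl]acetate | COC(=O)C[C@]1(O)OO[C@@](C)(C[C@H](C)CCCCCC/C=C\c2ccccc2)C[C@H]1C | target

## Step count and weak points

Total steps: 10. Longest linear sequence: 8 steps (1–4, then 7–10); steps 5–6 are the short branch.

Where each stereocentre comes from: C8 from 5 (step 2), C4 from 11 (step 5), the Z-alkene from step 3, C6 from step 10, and C3 by hemiketal equilibration after step 10.

**Step 7 (enediolate alkylation).** The regiochemistry rests on silyl equilibration and on steric preference for the carbon remote from the methyl group. The β-branched iodide is a slow electrophile, and C4 sits α to the product ketone.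

Fallback, setting out from 13 and 10 and coming back at 15: 13 is oxidised with Br2 (CH2Cl2, −78 °C) to (R)-3-methylcyclobutane-1,2-dione F1. Iodide 10 is converted (Mg, THF) into [(2R,9Z)-2-methyl-10-phenyldec-9-en-1-yl]magnesium iodide F2, which is added at −78 °C to the less hindered carbonyl of F1 (the one remote from the methyl group). This gives iodomagnesium (3R)-3-methyl-1-[(2R,9Z)-2-methyl-10-phenyldec-9-en-1-yl]-2-oxocyclobutan-1-olate F3, which is silylated in the flask with Me3SiCl to 15. The polarity of the C6–C7 bond formation is reversed (side chain as nucleophile) and the regiochemistry is fixed by sterics.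

**Step 9 (aerobic ring expansion).** The reaction type is known for cyclobutanols, but not for a 2-siloxy substrate. Competing loss of the acetate arm by β-scission, silyl loss and peroxyl-radical attack on the styrene are possible.

Fallback, setting out from 18 and coming back at 20: Bu4NF/AcOH (THF, 0 °C) removes the silyl group to give methyl 2-[(2R)-1,4-dihydroxy-2-methyl-4-[(2R,9Z)-2-methyl-10-phenyldec-9-en-1-yl]cyclobutyl]acetate F4. Pb(OAc)4 (CH2Cl2, 0 °C) cleaves the glycol to methyl (4R,8R,15Z)-4,8-dimethyl-3,6-dioxo-16-phenylhexadec-15-enoate F5. Ethereal H2O2 adds across the two ketones to methyl 2-[(4R)-3,6-dihydroxy-4-methyl-6-[(2R,9Z)-2-methyl-10-phenyldec-9-en-1-yl]-1,2-dioxan-3-yl]acetate F6, which PPTS/MgSO4 dehydrates to 20. Radical O2 insertion is replaced by glycol cleavage and two-electron peroxyketalisation.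

**Step 10 (proposed methylation).** Possible failures are ionisation at C3 instead of C6, attack of AlMe3 on the O–O bond, and methyl delivery syn to the departing oxygen.

Fallback with known chemistry, setting out from 20 and coming back at 22: PPh3 (CH2Cl2, rt) reduces the ozonide to the dioxo ester F5 described above. Ph3P=CH2 (2.2 equiv, THF, −78 → 0 °C; the first equivalent parks the β-keto ester as its enolate) methylenates the C6 ketone to methyl (4R,8R,15Z)-4,8-dimethyl-6-methylidene-3-oxo-16-phenylhexadec-15-enoate F7. Mukaiyama–Isayama hydroperoxysilylation (Co(acac)2 cat., O2, Et3SiH, ClCH2CH2Cl, rt) gives methyl (4R,8R,15Z)-4,6,8-trimethyl-3-oxo-16-phenyl-6-[(triethylsilyl)peroxy]hexadec-15-enoate F8 as both C6 epimers. HF·pyridine (THF, 0 °C) frees the hydroperoxide, which closes to 22 and to methyl 2-[(4R,6R)-3-hydroxy-4,6-dimethyl-6-[(2R,9Z)-2-methyl-10-phenyldec-9-en-1-yl]-1,2-dioxan-3-yl]acetate F9; the two are separated by HPLC. In this fallback C6 is formed without control (about 1:1), and competing hydroperoxidation of the styrene has to be limited by stopping at partial conversion.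

## Further compounds

F1 | step 7 | (R)-3-methylcyclobutane-1,2-dione | O=C1C(=O)C[C@H]1C
F2 | step 7 | [(2R,9Z)-2-methyl-10-phenyldec-9-en-1-yl]magnesium iodide | I[Mg]C[C@H](C)CCCCCC/C=C\c1ccccc1
F3 | step 7 | iodomagnesium (3R)-3-methyl-1-[(2R,9Z)-2-methyl-10-phenyldec-9-en-1-yl]-2-oxocyclobutan-1-olate | O=C1C(O[Mg]I)(C[C@H](C)CCCCCC/C=C\c2ccccc2)C[C@H]1C
F4 | step 9 | methyl 2-[(2R)-1,4-dihydroxy-2-methyl-4-[(2R,9Z)-2-methyl-10-phenyldec-9-en-1-yl]cyclobutyl]acetate | COC(=O)CC1(O)C(O)(C[C@H](C)CCCCCC/C=C\c2ccccc2)C[C@H]1C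
F5 | step 9 | methyl (4R,8R,15Z)-4,8-dimethyl-3,6-dioxo-16-phenylhexadec-15-enoate | COC(=O)CC(=O)[C@H](C)CC(=O)C[C@H](C)CCCCCC/C=C\c1ccccc1
F6 | step 9 | methyl 2-[(4R)-3,6-dihydroxy-4-methyl-6-[(2R,9Z)-2-methyl-10-phenyldec-9-en-1-yl]-1,2-dioxan-3-yl]acetate | COC(=O)CC1(O)OOC(O)(C[C@H](C)CCCCCC/C=C\c2ccccc2)C[C@H]1C
F7 | step 10 | methyl (4R,8R,15Z)-4,8-dimethyl-6-methylidene-3-oxo-16-phenylhexadec-15-enoate | COC(=O)CC(=O)[C@H](C)CC(=C)C[C@H](C)CCCCCC/C=C\c1ccccc1
F8 | step 10 | methyl (4R,8R,15Z)-4,6,8-trimethyl-3-oxo-16-phenyl-6-[(triethylsilyl)peroxy]hexadec-15-enoate | COC(=O)CC(=O)[C@H](C)CC(C)(OO[Si](CC)(CC)CC)C[C@H](C)CCCCCC/C=C\c1ccccc1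
F9 | step 10 | methyl 2-[(4R,6R)-3-hydroxy-4,6-dimethyl-6-[(2R,9Z)-2-methyl-10-phenyldec-9-en-1-yl]-1,2-dioxan-3-yl]acetate | COC(=O)CC1(O)OO[C@](C)(C[C@H](C)CCCCCC/C=C\c2ccccc2)C[C@H]1C
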